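- At 40.0 min the alpha run, which is this flask, still holds 21.0% of its substrate, the limiting reagent, and that entry barely moved from 22.0% at 20.0 min.

all flasks: substrate 41 mM; partner 61.5 mM; free catalyst 0.20 mM
- alpha: second catalyst 2 mM; temperature 110 °C; the very flask that is asked about, followed so far
- eta: second catalyst 2 mM; temperature 95 °C; run made earlier
- flask: second catalyst 2.0 mM; temperature 110 °C; time 40 min

| run | time / min | product / % | substrate / % |
|---|---|---|---|
| alpha | 3.00 | 15 | 63 |
| alpha | 6.00 | 34 | 50 |
| alpha | 12.0 | 48 | 30 |
| alpha | 20.0 | 52 | 22 |
| alpha | 40.0 | 58 | 21 |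
| eta | 6.00 | 24 | 56 |
| eta | 12.0 | 40 | 39 |
| eta | 25.0 | 61 | 24 |
| eta | 40.0 | 65 | 15 |
| eta | 80.0 | 71 | 16 |

(each reading ± 2 percentage points)

- product taken out counts as made
- the analysis behind the earlier runs scatters by 2 percentage points, standard deviation
- "the catalyst" is free catalyst with its forms; second catalyst is a second catalyst
- additions bring no volume worth counting

- green: change nothing and wait 12 min more
- blue: at 40 min take out 90% of the product then present, then wait 12 min
- violet: at 40 min raise the temperature by 15 K, then wait 12 min
- red: at 40 min add partner, 100% of the amount charged, then wait 12 min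
- grey: at 40 min add free catalyst, 50.0% of the amount charged, then wait 12 min

- product, in percent of the substrate first charged, at 40 min
- the remedy with the largest gain of product, or "none" below 2 percentage points (green / blue / violet / red / grey / none)
- product present, with what was taken out counted in, in percent of the substrate first charged, after violet
- product present, with what was taken out counted in, in percent of the substrate first charged, after grey

- Ledger at 40.0 min, in fractions of the charge: product 58.0%, substrate 21.0%, and unaccounted 21 percentage points, which closes the books. The gap was already 22 points at 3.00 min.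
- In the alpha run at 40.0 min, product over substrate consumed reads 0.734.
- At one partner per product, 0.613 of the partner remains in the alpha run, so the stall is not a shortage of partner.
- I read the stall as a loss of free catalyst and carry one quantity: the stall depth, the common logarithm of charge over substrate left at the stall, here 0.678 decades.
- The eta run, cooler, reads 0.796 decades at 80.0 min, so the hotter alpha run shows the shallower stall, and I book green, blue, red and violet at 58.0%, which is also my figure for the product now.
- My reckoning: if depth scales with dose, grey's half dose buys 0.339 decades. Substrate falls to 0.0962, and product reaches 0.664, so my choice is grey.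
- The forecast says 57.5% (55.5% to 59.5%), best grey, violet 62% (56% to 66%), grey 67% (61% to 72%), because flat substrate beside rising product “favours catalyst death”. My violet figure is lower than its figure, and my grey figure is lower than its figure too.
- The flask gives 57.8%, best grey with a gain of 6.8 points, violet 57.8%, grey 64.6%.

    substrate + free catalyst ⇌ free catalyst + open intermediate (K = 0.160, k = 437 M⁻¹ s⁻¹, Ea = 46.0 kJ mol⁻¹, ΔH = −30.0 kJ mol⁻¹)
    free catalyst + product → spent catalyst (k = 0.277 M⁻¹ s⁻¹, Ea = 66.0 kJ mol⁻¹)
    partner + catalyst intermediate → second catalyst + product (k = 47.2 M⁻¹ s⁻¹, Ea = 36.0 kJ mol⁻¹)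
    second catalyst ⇌ dormant form (K = 0.257, k = 0.0197 s⁻¹, Ea = 114 kJ mol⁻¹, ΔH = −22.0 kJ mol⁻¹)
    second catalyst + open intermediate ⇌ catalyst intermediate (K = 5.00 M⁻¹, k = 9.35 M⁻¹ s⁻¹, Ea = 65.0 kJ mol⁻¹, ΔH = −8.00 kJ mol⁻¹)
    open intermediate → decomposed reagent (k = 0.00308 s⁻¹, Ea = 118 kJ mol⁻¹)
    (constants at 110 °C)

- At 40.0 min free catalyst stands at 0% and spent catalyst at >99.9%. Grey's gain, divided by 0.734, amounts to 0.253 decades of the 0.339 booked. With 150 mM of partner and the same catalyst, the neighbour flask ends with substrate at 17.2%, a depth of 0.764 decades.

The readings stem from a simulated flask with made-up constants, and the scatter is random.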